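Locants: the lower unit uses flavan numbering (O1, C2, C3, C4, C4a, C5–C8, C8a; O5 and O7 are the oxygens on C5 and C7). The upper unit uses primed benzofuran numbering (O1', C2', C3', C3a', C4'–C7', C7a'). Cα is the linking methine.

Structural features

The target is built from two C6-C3-C6 units. The lower one is an intact (+)-catechin: aromatic ring A (C4a, C5–C8, C8a), pyran ring C (O1, C2, C3, C4) and catechol ring B on C2, with adjacent centres C2 (R) and C3 (S). The upper one is rearranged to a 4',6'-dihydroxy-2',3'-dihydrobenzofuran (aromatic ring D; five-membered ring F = O1', C2', C3', C3a', C7a'), and its C2' carries a methine, Cα, that also bears a second catechol (ring E) and C8 of ring A. Cα (R) and C2' (S) are therefore vicinal stereocentres on a freely rotating exocyclic bond, and no ring of the target contains both. Cα is a diarylmethine wedged between the two ortho oxygens of C8 (O7 on C7, O1 on C8a), so the Cα–C8 bond is hindered towards cross-coupling and, like an interflavan bond, is cleaved again by acid. The fragile groups are the eight phenols (two catechols, sensitive to air and base), C2 (which epimerises in base through a ring-B quinone methide) and the benzylic C2–O1 bond. The real difficulty is the Cα/C2' pair, relative and absolute, together with C8-versus-C6 regiochemistry, because every ionic way of making Cα–C8 passes through a planar Cα whose faces differ only through C2'. The key step exploits the six-atom array O7–C7–C8–Cα–C2'–C3': ring A hides a 1-oxadiene (O7=C7–C8=Cα), ring F hides a dienophile (C2'=C3'), and C3' is a methylene benzylic to the trioxygenated ring D, so a temporary C3'–O7 bond can later be removed without trace.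

Logic of the disconnections

18 to 17. Bonds cut: eight O–CH2Ph bonds (O5, O3, two on ring B, two on ring E, O4', O6'). The free polyphenol cannot be carried through organometallic or acidic steps, and one protecting group that leaves in one neutral operation is the simplest answer. The forward step must spare C2–O1, C2'–O1' and Cα–C8.

17 to 16. This transform is a reconnection: one C3'–H of 17 is exchanged for a C3'–O7 bond. It ties the rotating Cα–C2' bond into a pyran (O7, C7, C8, Cα, C2', C3'), turns an acyclic 1,2-relationship into a ring relationship, and uncovers a [4+2] retron. The forward step must break C3'–O7 reductively in the presence of C2–O1 and eight benzyl ethers without loss of H2'. That selectivity rests on the three oxygens of ring D that stabilise charge at C3'.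

16 to 14 and 15 (15 arising from 10). Bonds cut: Cα–C2' and O7–C3', the key disconnection. In one sentence: a catalyst-controlled, dearomative oxa-[4+2] cycloaddition of 15 onto the C2'=C3' bond of 14. The cut runs through the bond between the two difficult stereocentres and not through Cα–C8. It removes three stereocentres and one ring and gives a flat achiral partner (14) and a partner (10) whose Cα configuration is irrelevant. The forward step needs regiocontrol (Cα to C2'), endo control, facial control, and ring closure faster than rearomatisation.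

10 to 7 and 9 (9 from 8). Bond cut: Cα–C1 of ring E. An unhindered aryl nucleophile adds to a formyl group, so the congestion at C8 never has to be overcome in a coupling of two large partners. No stereocontrol is required, and the only demand is gentle isolation of the acid-labile 10.

7 to 6 to 4. Bonds concerned: the O7–benzyl bond (restored in the backward sense) and C8–CHO. The formyl group is both the Cα carbon and the handle that singles out O7 among five benzyl ethers by chelation. The forward steps need clean bromine–lithium exchange and cleavage of the one ether ortho to the carbonyl.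

4 to 3 to 2 to 1. Bonds cut: C8–Br, then O3–benzyl, then four phenolic O–benzyl bonds. C2 and C3 come from the chiral pool, and bromination settles C8 versus C6 before any C–C bond is made. The forward steps must avoid basic conditions while free phenols are present.

14 to 12 to 11. Changes: C2'=C3' back to C3'=O with C2'H2, then two O–benzyl bonds. The oxygenation pattern of ring D and the O1'–C2' bond are bought with 11. The forward steps are a reduction-dehydration and a double etherification.

Other disconnections considered

Alternative 1: the first that comes to mind, a cut at Cα–C8.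
- Forward key step: Lewis-acid ionisation of the enantiopure dihydrobenzofuranyl carbinol A1, then Friedel–Crafts capture of the p-alkoxybenzyl cation by C8 of 3, giving the nona-O-benzyl ether A2.
- The cation is planar, and its faces differ only through C2'. In the conformer of least A(1,3) strain (H2' eclipsing ring E), O1' and C3' occupy the two faces.
- Steric approach anti to C3'H2 leads to αR, whereas through-space assistance by O1' directs attack anti to oxygen and leads to αS. The two arguments oppose each other.
- The new bond is also reversible under the acid that forms it, so any kinetic preference can drain away.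
- A1 needs its own asymmetric epoxidation and 5-exo closure sequence, so no steps are saved.
- The chosen plan replaces this open-chain induction by a cyclic transition state.

Alternative 2: cuts at Cα–C8 and then O1'–C2'.
- Forward key step: invertive Friedel–Crafts opening of the trans-epoxide A3 at its benzylic carbon by C8 of 3, giving alcohol A4. Desilylation and Mitsunobu closure (second inversion) then give A2.
- The double inversion on a trans-epoxide does map onto the target. It depends, however, on SN2 character at a 3,4-dialkoxybenzylic epoxide carbon, where ionisation to the open cation is easy. That returns the facial problem of Alternative 1.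
- Competing paths are Meinwald-type rearrangement to a ketone and 6-endo closure to a flavan-3-ol.
- The plan also needs an orthogonal group on one ring-D oxygen and an asymmetric epoxidation of an unfunctionalised, very electron-rich olefin (Shi epoxidation).
- It is longer, and its stereocentres are set one at a time.

Alternative 3: a ring-contractive union of two flavan-3-ols.
- Forward key step: ionisation of the (−)-epicatechin-derived triflate A5 with a 1,2-shift of O1 from C2 to C3 (inversion at C3, pyran to dihydrofuran), then capture of the C2 cation by C8 of 3 anti to oxygen (inversion at C2). On paper this converts 2R,3R into αR,2'S and gives A2 in very few steps.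
- The O1 shift needs the C3–O bond antiperiplanar to O1–C2. This occurs only in the minor half-chair, which has ring B axial.
- In the dominant half-chair the axial leaving group is antiperiplanar to H2 and H4. A hydride shift to the O1-stabilised 2-flavanyl cation, or elimination to flavenes, should therefore win. Ring A (C4a) is also placed to participate.
- An aryl-ether oxygen is a weak bridging group, so the Cα cation would open and the promised stereospecificity would be lost.
- This is the shortest plan but the least defensible one.

Key step: step 9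

Remark on the chemistry (assumption): the (R)-configured catalyst of step 9 is taken to cover the Si face of Cα in 15. If the sense of induction is the opposite, the (S)-catalyst is used with no other change.

Step 1
Reactants: 1 (+)-catechin, (2R,3S)-2-(3,4-dihydroxyphenyl)chroman-3,5,7-triol
Product: 2 (2R,3S)-5,7-bis(benzyloxy)-2-[3,4-bis(benzyloxy)phenyl]chroman-3-ol
Conditions: BnBr (4.4 equiv), K2CO3, DMF, 0 °C to rt
Reagents that add atoms: benzyl bromide, BrCc1ccccc1
Why: Williamson etherification; carbonate deprotonates only the four phenols, so the secondary C3–OH stays free, and the weak base at low temperature avoids epimerisation of C2 through the ring-B quinone methide.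

Step 2
Reactants: 2 (2R,3S)-5,7-bis(benzyloxy)-2-[3,4-bis(benzyloxy)phenyl]chroman-3-ol
Product: 3 (2R,3S)-3,5,7-tris(benzyloxy)-2-[3,4-bis(benzyloxy)phenyl]chroman
Conditions: NaH, BnBr, DMF, 0 °C to rt
Reagents that add atoms: benzyl bromide, BrCc1ccccc1
Why: Williamson etherification of the C3 alkoxide; with all phenols masked no quinone methide can form, so C2 and C3 are untouched, and the acidic OH is removed before the organometallic steps.

Step 3
Reactants: 3 (2R,3S)-3,5,7-tris(benzyloxy)-2-[3,4-bis(benzyloxy)phenyl]chroman
Product: 4 (2R,3S)-8-bromo-3,5,7-tris(benzyloxy)-2-[3,4-bis(benzyloxy)phenyl]chroman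
Conditions: NBS (1.0 equiv), CH2Cl2, −78 °C to rt
Reagents that add atoms: N-bromosuccinimide, O=C1CCC(=O)N1Br
Why: Electrophilic aromatic bromination; ring A is far more electron-rich than ring B, and of its two free positions C8 is the more reactive in 5,7-di-O-benzylated flavan-3-ols, so one equivalent at low temperature should stop at the 8-bromide and settle C8 versus C6.

Step 4
Reactants: 4 (2R,3S)-8-bromo-3,5,7-tris(benzyloxy)-2-[3,4-bis(benzyloxy)phenyl]chroman
Product: 6 (2R,3S)-3,5,7-tris(benzyloxy)-2-[3,4-bis(benzyloxy)phenyl]chroman-8-carbaldehyde, via 8-lithio arene 5 (not isolated)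
Conditions: n-BuLi, THF, −78 °C; DMF, −78 °C to 0 °C; H2O
Reagents that add atoms: N,N-dimethylformamide, CN(C)C=O (formyl carbon and oxygen of 6); n-butyllithium, [Li]CCCC (lithium of 5)
Why: Bromine–lithium exchange followed by formylation with DMF (Bouveault aldehyde synthesis); exchange at −78 °C is faster than benzylic deprotonation or Wittig rearrangement of the benzyl ethers, and the small electrophile tolerates the two ortho oxygens of C8.

Step 5
Reactants: 6 (2R,3S)-3,5,7-tris(benzyloxy)-2-[3,4-bis(benzyloxy)phenyl]chroman-8-carbaldehyde
Product: 7 (2R,3S)-3,5-bis(benzyloxy)-2-[3,4-bis(benzyloxy)phenyl]-7-hydroxychroman-8-carbaldehyde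
Conditions: MgBr2·OEt2 (2 equiv), toluene/Et2O, 80 °C; 1 M HCl work-up
Reagents that add atoms: none
Why: Chelation-controlled ether cleavage; Mg(II) binds the formyl oxygen and O7 in a six-membered chelate and bromide removes the primary benzyl group by SN2. The only other ortho oxygen, O1, carries the secondary carbon C2, which resists SN2, and the ethers at O5, O3 and ring B cannot chelate.

Step 6
Reactants: 7 (2R,3S)-3,5-bis(benzyloxy)-2-[3,4-bis(benzyloxy)phenyl]-7-hydroxychroman-8-carbaldehyde; 8 4-bromo-1,2-bis(benzyloxy)benzene
Product: 10 (2R,3S)-3,5-bis(benzyloxy)-2-[3,4-bis(benzyloxy)phenyl]-8-{[3,4-bis(benzyloxy)phenyl](hydroxy)methyl}chroman-7-ol (both Cα epimers), via arylmagnesium bromide 9 (not isolated)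
Conditions: 8, Mg, THF, rt to 40 °C; then 7 (0.4 equiv relative to 9), THF, −78 °C to 0 °C; pH 7 buffer
Reagents that add atoms: magnesium, [Mg] (magnesium of 9)
Why: Grignard addition to a salicylaldehyde; the first equivalent of 9 forms the magnesium phenoxide and the second adds to the formyl group. Cα is formed as a mixture of epimers, which does not matter because it becomes planar in step 9, and a neutral work-up keeps the acid-labile benzhydrol intact.

Step 7
Reactants: 11 4,6-dihydroxybenzofuran-3(2H)-one
Product: 12 4,6-bis(benzyloxy)benzofuran-3(2H)-one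
Conditions: BnBr (2.2 equiv), K2CO3, DMF, rt to 50 °C
Reagents that add atoms: benzyl bromide, BrCc1ccccc1
Why: Williamson etherification of both phenols; the phenoxides are formed and alkylated in preference to the C2 methylene under carbonate conditions.

Step 8
Reactants: 12 4,6-bis(benzyloxy)benzofuran-3(2H)-one
Product: 14 4,6-bis(benzyloxy)benzofuran, via dihydrobenzofuran-3-ol 13 (not isolated)
Conditions: NaBH4, THF/MeOH, 0 °C to rt; then 1 M HCl, rt
Reagents that add atoms: none
Why: Hydride reduction of the ketone followed by acid-catalysed E1 dehydration; the C3 cation is stabilised by the three ring oxygens and loss of a C2 proton is driven by aromatisation to the benzofuran.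

Step 9
Reactants: 10 (2R,3S)-3,5-bis(benzyloxy)-2-[3,4-bis(benzyloxy)phenyl]-8-{[3,4-bis(benzyloxy)phenyl](hydroxy)methyl}chroman-7-ol (both Cα epimers); 14 4,6-bis(benzyloxy)benzofuran
Product: 16 all-cis cycloadduct (αR,2'R,3'R,2R,3S) in which new Cα–C2' and O7–C3' bonds close a pyran between ring A and ring F (octa-O-benzyl; Hα H2' H3' on one face), via (E)-o-quinone methide 15 (not isolated)
Conditions: (R)-3,3'-bis(2,4,6-triisopropylphenyl)-1,1'-binaphthyl-2,2'-diyl N-triflylphosphoramide (10 mol %), 14 (3 equiv), 5 Å MS, toluene, −40 °C, slow addition of 10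
Reagents that add atoms: none
Why: Proposed new method: the acid dehydrates both Cα epimers of 10 to the hydrogen-bonded o-quinone methide 15, C2' of 14 attacks Cα, and O7 closes on C3' in a concerted but strongly asynchronous inverse-electron-demand oxa-[4+2] cycloaddition that dearomatises the furan ring of 14. The closest known reaction type is the chiral N-triflylphosphoramide-catalysed [4+2] cycloaddition of o-quinone methides, generated from o-hydroxybenzhydrols, with styrenes to give cis-2,4-diarylchromans; the C2'=C3' bond of 14 serves here as a cyclic, β-oxygenated 2,4,6-trialkoxystyrene, a dienophile class for which this reaction has not been shown. The only ring closed is the pyran O7–C7–C8–Cα–C2'–C3', by [4+2] cycloaddition or, in the stepwise limit, by 6-exo-trig capture of the C3' cation by O7. Cα (R) is controlled by the catalyst, whose anion is anchored by a hydrogen bond at O7 and covers the Si face of Cα so that 14 adds to the Re face, the remote centres C2 and C3 acting only as a matched or mismatched perturbation. C2' is controlled relative to Cα by the transition-state geometry: ring E stands outside the heterodiene (E-15; the Z form cannot reach the cycloaddition geometry and drains into E through the zwitterionic benzhydryl cation/phenoxide form) and ring D stacks endo under the electron-poor dienone, which places ring E, O1' and C3a' on one face of the new pyran, the relative configuration of the target. C3' is fixed by the suprafacial addition that the 5/6 cis-fusion enforces and is erased in step 10. The regiochemistry needed (Cα to C2', not to C3', C5' or C7') is secured by ring D, whose oxygens O1', O4' and O6' stabilise charge at C3' without loss of benzene aromaticity, and closure must outrun loss of H2', which the intramolecular O7 nucleophile, the weakly basic counter-anion and the low temperature favour. Excess 14 and slow addition of 10 keep C6 of a second molecule from competing for 15.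

Step 10
Reactants: 16 all-cis cycloadduct (αR,2'R,3'R,2R,3S)
Product: 17 octa-O-benzyl ether of the target with free O7–H (αR,2'S,2R,3S)
Conditions: Et3SiH (20 equiv), CF3CO2H (10 equiv), CH2Cl2, −40 °C
Reagents that add atoms: none
Why: Ionic hydrogenation (reductive cleavage of a benzylic ether); protonation at O7 releases the phenol and a C3' cation stabilised by O1', O4' and O6', far better than a cation at C2 of ring C (one para oxygen, β-alkoxy group), so only C3'–O7 should ionise, and a large excess of silane at low temperature captures the cation before it loses H2' or fragments. C3' becomes a methylene, Cα and C2' are not touched, and C2' now reads S only because the CIP ranking of its neighbours changes.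

Step 11
Reactants: 17 octa-O-benzyl ether of the target with free O7–H
Product: 18 target, (2R,3S)-8-{(R)-[(2S)-4,6-dihydroxy-2,3-dihydrobenzofuran-2-yl](3,4-dihydroxyphenyl)methyl}-2-(3,4-dihydroxyphenyl)chroman-3,5,7-triol
Conditions: H2 (1 atm), Pd(OH)2/C, THF/MeOH, rt; filtration under argon
Reagents that add atoms: none
Why: Catalytic hydrogenolysis of eight primary benzyl ethers under neutral conditions; the cyclic secondary C2–O1 bond is much slower to cleave, C2'–O1' is not benzylic, and no stereocentre is involved.

Compound list
1 | (+)-catechin, (2R,3S)-2-(3,4-dihydroxyphenyl)chroman-3,5,7-triol | Oc1cc(O)c2c(c1)O[C@H](c1ccc(O)c(O)c1)[C@@H](O)C2 | starting material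
2 | (2R,3S)-5,7-bis(benzyloxy)-2-[3,4-bis(benzyloxy)phenyl]chroman-3-ol | C(c3ccccc3)Oc1cc(OCc3ccccc3)c2c(c1)O[C@H](c1ccc(OCc3ccccc3)c(OCc3ccccc3)c1)[C@@H](O)C2 | intermediate
3 | (2R,3S)-3,5,7-tris(benzyloxy)-2-[3,4-bis(benzyloxy)phenyl]chroman | C(c3ccccc3)Oc1cc(OCc3ccccc3)c2c(c1)O[C@H](c1ccc(OCc3ccccc3)c(OCc3ccccc3)c1)[C@@H](OCc3ccccc3)C2 | intermediate
4 | (2R,3S)-8-bromo-3,5,7-tris(benzyloxy)-2-[3,4-bis(benzyloxy)phenyl]chroman | C(c3ccccc3)Oc1cc(OCc3ccccc3)c2c(c1Br)O[C@H](c1ccc(OCc3ccccc3)c(OCc3ccccc3)c1)[C@@H](OCc3ccccc3)C2 | intermediate
5 | 8-lithio derivative of 3 (not isolated) | C(c3ccccc3)Oc1cc(OCc3ccccc3)c2c(c1[Li])O[C@H](c1ccc(OCc3ccccc3)c(OCc3ccccc3)c1)[C@@H](OCc3ccccc3)C2 | intermediate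
6 | (2R,3S)-3,5,7-tris(benzyloxy)-2-[3,4-bis(benzyloxy)phenyl]chroman-8-carbaldehyde | C(c3ccccc3)Oc1cc(OCc3ccccc3)c2c(c1C=O)O[C@H](c1ccc(OCc3ccccc3)c(OCc3ccccc3)c1)[C@@H](OCc3ccccc3)C2 | intermediate
7 | (2R,3S)-3,5-bis(benzyloxy)-2-[3,4-bis(benzyloxy)phenyl]-7-hydroxychroman-8-carbaldehyde | Oc1cc(OCc3ccccc3)c2c(c1C=O)O[C@H](c1ccc(OCc3ccccc3)c(OCc3ccccc3)c1)[C@@H](OCc3ccccc3)C2 | intermediate
8 | 4-bromo-1,2-bis(benzyloxy)benzene | Brc1ccc(OCc2ccccc2)c(OCc2ccccc2)c1 | starting material
9 | 3,4-bis(benzyloxy)phenylmagnesium bromide (not isolated) | Br[Mg]c1ccc(OCc2ccccc2)c(OCc2ccccc2)c1 | intermediate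
10 | (2R,3S)-3,5-bis(benzyloxy)-2-[3,4-bis(benzyloxy)phenyl]-8-{[3,4-bis(benzyloxy)phenyl](hydroxy)methyl}chroman-7-ol, both epimers at Cα | Oc1cc(OCc3ccccc3)c2c(c1C(O)c1ccc(OCc3ccccc3)c(OCc3ccccc3)c1)O[C@H](c1ccc(OCc3ccccc3)c(OCc3ccccc3)c1)[C@@H](OCc3ccccc3)C2 | intermediate
11 | 4,6-dihydroxybenzofuran-3(2H)-one | O=C1COc2cc(O)cc(O)c12 | starting material
12 | 4,6-bis(benzyloxy)benzofuran-3(2H)-one | O=C1COc2cc(OCc3ccccc3)cc(OCc3ccccc3)c12 | intermediate
13 | 4,6-bis(benzyloxy)-2,3-dihydrobenzofuran-3-ol, racemic (not isolated) | OC1COc2cc(OCc3ccccc3)cc(OCc3ccccc3)c12 | intermediate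
14 | 4,6-bis(benzyloxy)benzofuran | c1coc2cc(OCc3ccccc3)cc(OCc3ccccc3)c12 | intermediate
15 | (E)-o-quinone methide, (2R,3S)-3,5-bis(benzyloxy)-2-[3,4-bis(benzyloxy)phenyl]-8-[(E)-3,4-bis(benzyloxy)benzylidene]-3,4-dihydro-2H-chromen-7(8H)-one (not isolated) | O=C1C=C(OCc3ccccc3)C2=C(/C1=C\c1ccc(OCc3ccccc3)c(OCc3ccccc3)c1)O[C@H](c1ccc(OCc3ccccc3)c(OCc3ccccc3)c1)[C@@H](OCc3ccccc3)C2 | intermediate
16 | all-cis cycloadduct (αR,2'R,3'R,2R,3S): 17 with an O7–C3' bond in place of O7–H and one C3'–H; pyran O7–C7–C8–Cα–C2'–C3' cis-fused to ring F | C(c7ccccc7)Oc1cc(OCc7ccccc7)c2c(c1)O[C@H]3[C@@H]2Oc4cc(OCc7ccccc7)c5c(c4[C@H]3c6ccc(OCc7ccccc7)c(OCc7ccccc7)c6)O[C@H](c6ccc(OCc7ccccc7)c(OCc7ccccc7)c6)[C@@H](OCc7ccccc7)C5 | intermediate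
17 | (2R,3S)-3,5-bis(benzyloxy)-2-[3,4-bis(benzyloxy)phenyl]-8-{(R)-[(2S)-4,6-bis(benzyloxy)-2,3-dihydrobenzofuran-2-yl][3,4-bis(benzyloxy)phenyl]methyl}chroman-7-ol | C(c4ccccc4)Oc1cc(OCc4ccccc4)c2c(c1)O[C@H]([C@H](c1ccc(OCc4ccccc4)c(OCc4ccccc4)c1)c1c(O)cc(OCc4ccccc4)c3c1O[C@H](c1ccc(OCc4ccccc4)c(OCc4ccccc4)c1)[C@@H](OCc4ccccc4)C3)C2 | intermediate
18 | (2R,3S)-8-{(R)-[(2S)-4,6-dihydroxy-2,3-dihydrobenzofuran-2-yl](3,4-dihydroxyphenyl)methyl}-2-(3,4-dihydroxyphenyl)chroman-3,5,7-triol | Oc1cc(O)c2c(c1)O[C@H]([C@H](c1ccc(O)c(O)c1)c1c(O)cc(O)c3c1O[C@H](c1ccc(O)c(O)c1)[C@@H](O)C3)C2 | target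

Total step count: 11 (branch 1: steps 1–6; branch 2: steps 7–8; union and endgame: steps 9–11).
Longest linear sequence: 9 steps (1, 2, 3, 4, 5, 6, 9, 10, 11).

Steps least certain to work

Step 9 (key step, proposed new method).
- The most likely failure is rearomatisation: loss of H2' from the C3' cation before O7 closes, or after the acid re-ionises the C3'–O7 bond. The benzofuran is the thermodynamic sink.
- Friedel–Crafts attack through the benzenoid positions C5'/C7' of ring D is also possible.
- Facial selectivity may be poor if catalyst and substrate are mismatched, or if ring E, crowded against O1, distorts the heterodiene.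
- The fallback uses known chemistry, sets out from 10 and 14, and returns at 17. It takes the rearomatised product as its goal and sets the two centres one after the other.
- A chiral phosphoric acid catalysed 1,4-addition of the electron-rich heteroarene 14 to 15 gives the 2-(diarylmethyl)benzofuran F1 with Cα (R). The known type is the asymmetric conjugate addition of (hetero)arenes to o-quinone methides formed in situ, which gives triarylmethanes.
- The C2'=C3' bond of F1 is then hydrogenated with a chiral ruthenium N-heterocyclic carbene catalyst. The known type is the asymmetric hydrogenation of 2-substituted benzofurans. This sets C2' under catalyst control, leaves the benzyl ethers alone, gives 17 directly, and makes step 10 unnecessary.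

Step 10.
- The C3' cation may lose H2', with scrambling of C2' on reprotonation.
- It may also fragment at the C2'–Cα bond (reverse of the C–C bond formation), after which the silane would reduce the diarylmethyl cation. Both paths are unimolecular and gain on hydride capture as the temperature rises.
- Acid cleavage of Cα–C8 is a further risk.
- The fallback sets out from 16 and returns at 18. It reverses the order of the endgame and avoids the free cation.
- Hydrogenolysis (H2, Pd(OH)2/C) first gives the heptaphenol F2.
- With O4'–H and O6'–H free, the C3'–O7 bond opens under neutral to weakly basic conditions by expulsion of the O7 phenoxide, giving a ring-D quinone methide. NaBH4 in degassed aqueous ethanol should reduce C3' as soon as it is unmasked. The known type is the borohydride reduction of o- or p-hydroxybenzyl ethers through quinone methides. The product is 18.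

Step 5.
- The Lewis acid may open ring C at the benzylic C2–O1 bond through the alternative O1/formyl chelate, or may remove a second benzyl group on prolonged heating.
- The fallback sets out from 4 and returns at 10. It makes the C–C bond first and moves the differentiation of O7 to a ketone.
- Bromine–lithium exchange of 4 and addition to commercial 3,4-bis(benzyloxy)benzaldehyde gives the fully benzylated carbinol F3.
- Oxidation (MnO2) gives the benzophenone F4.
- One equivalent of BCl3 at −78 °C removes only the benzyl group held in the ketone chelate and gives the 7-hydroxybenzophenone F5.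
- NaBH4 then reduces F5 to 10.

Step 6.
- Premature ionisation of 10 during work-up or chromatography, followed by self-condensation through C6, is the likely loss, because both aryl groups stabilise the Cα cation strongly.
- The fallback sets out from 7 and returns at 16. It never isolates a benzhydrol.
- Compound 7 is converted (Boc2O, i-Pr2NEt, cat. DMAP) into the tert-butyl carbonate F6.
- Addition of 9 at −78 °C in the presence of 14 gives an alkoxide that takes over the Boc group from O7 and expels tert-butyl carbonate. This generates 15 under basic conditions (known anionic generation of o-quinone methides), and 15 is trapped by 14 to give 16.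
- Facial control then rests on the substrate alone, and the diastereomers would have to be separated.

Further compounds
F1 | step 9 | (2R,3S)-3,5-bis(benzyloxy)-2-[3,4-bis(benzyloxy)phenyl]-8-{(R)-[4,6-bis(benzyloxy)benzofuran-2-yl][3,4-bis(benzyloxy)phenyl]methyl}chroman-7-ol | C(c4ccccc4)Oc1cc(OCc4ccccc4)c2cc([C@H](c5ccc(OCc4ccccc4)c(OCc4ccccc4)c5)c5c(O)cc(OCc4ccccc4)c3c5O[C@H](c5ccc(OCc4ccccc4)c(OCc4ccccc4)c5)[C@@H](OCc4ccccc4)C3)oc2c1
F2 | step 10 | fully debenzylated cycloadduct (heptaphenol, αR,2'R,3'R,2R,3S) | Oc1cc(O)c2c(c1)O[C@H]3[C@@H]2Oc4cc(O)c5c(c4[C@H]3c6ccc(O)c(O)c6)O[C@H](c6ccc(O)c(O)c6)[C@@H](O)C5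
F3 | step 5 | (2R,3S)-3,5,7-tris(benzyloxy)-2-[3,4-bis(benzyloxy)phenyl]chroman-8-yl 3,4-bis(benzyloxy)phenyl carbinol, both epimers | C(c3ccccc3)Oc1cc(OCc3ccccc3)c2c(c1C(O)c1ccc(OCc3ccccc3)c(OCc3ccccc3)c1)O[C@H](c1ccc(OCc3ccccc3)c(OCc3ccccc3)c1)[C@@H](OCc3ccccc3)C2
F4 | step 5 | (2R,3S)-3,5,7-tris(benzyloxy)-2-[3,4-bis(benzyloxy)phenyl]chroman-8-yl 3,4-bis(benzyloxy)phenyl ketone | C(c3ccccc3)Oc1cc(OCc3ccccc3)c2c(c1C(=O)c1ccc(OCc3ccccc3)c(OCc3ccccc3)c1)O[C@H](c1ccc(OCc3ccccc3)c(OCc3ccccc3)c1)[C@@H](OCc3ccccc3)C2
F5 | step 5 | (2R,3S)-3,5-bis(benzyloxy)-2-[3,4-bis(benzyloxy)phenyl]-7-hydroxychroman-8-yl 3,4-bis(benzyloxy)phenyl ketone | Oc1cc(OCc3ccccc3)c2c(c1C(=O)c1ccc(OCc3ccccc3)c(OCc3ccccc3)c1)O[C@H](c1ccc(OCc3ccccc3)c(OCc3ccccc3)c1)[C@@H](OCc3ccccc3)C2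
F6 | step 6 | tert-butyl (2R,3S)-3,5-bis(benzyloxy)-2-[3,4-bis(benzyloxy)phenyl]-8-formylchroman-7-yl carbonate | CC(C)(C)OC(=O)Oc1cc(OCc3ccccc3)c2c(c1C=O)O[C@H](c1ccc(OCc3ccccc3)c(OCc3ccccc3)c1)[C@@H](OCc3ccccc3)C2
A1 | alternative 1 | [(2S)-4,6-bis(benzyloxy)-2,3-dihydrobenzofuran-2-yl][3,4-bis(benzyloxy)phenyl]methanol | C(c4ccccc4)Oc1cc(OCc4ccccc4)c2c(c1)O[C@H](C(O)c1ccc(OCc4ccccc4)c(OCc4ccccc4)c1)C2
A2 | alternative 1 | nona-O-benzyl ether of the target (αR,2'S,2R,3S) | C(c4ccccc4)Oc1cc(OCc4ccccc4)c2c(c1)O[C@H]([C@H](c1ccc(OCc4ccccc4)c(OCc4ccccc4)c1)c1c(OCc4ccccc4)cc(OCc4ccccc4)c3c1O[C@H](c1ccc(OCc4ccccc4)c(OCc4ccccc4)c1)[C@@H](OCc4ccccc4)C3)C2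
A3 | alternative 2 | (R,R)-trans-epoxide, 2-[3,4-bis(benzyloxy)phenyl]-3-[2-(tert-butyldimethylsilyloxy)-4,6-bis(benzyloxy)benzyl]oxirane | CC(C)(C)[Si](C)(C)Oc1cc(OCc2ccccc2)cc(OCc2ccccc2)c1C[C@H]1O[C@@H]1c1ccc(OCc2ccccc2)c(OCc2ccccc2)c1
A4 | alternative 2 | (1R,2R)-1-[3,4-bis(benzyloxy)phenyl]-1-(penta-O-benzylcatechin-8-yl)-3-[2-(tert-butyldimethylsilyloxy)-4,6-bis(benzyloxy)phenyl]propan-2-ol | CC(C)(C)[Si](C)(C)Oc1cc(OCc4ccccc4)cc(OCc4ccccc4)c1C[C@@H](O)[C@H](c1ccc(OCc4ccccc4)c(OCc4ccccc4)c1)c1c(OCc4ccccc4)cc(OCc4ccccc4)c3c1O[C@H](c1ccc(OCc4ccccc4)c(OCc4ccccc4)c1)[C@@H](OCc4ccccc4)C3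
A5 | alternative 3 | (2R,3R)-5,7-bis(benzyloxy)-2-[3,4-bis(benzyloxy)phenyl]chroman-3-yl trifluoromethanesulfonate | C(c3ccccc3)Oc1cc(OCc3ccccc3)c2c(c1)O[C@H](c1ccc(OCc3ccccc3)c(OCc3ccccc3)c1)[C@H](OS(=O)(=O)C(F)(F)F)C2
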